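**Plan**
- Retrosynthetic cuts: the C8 ester; then the furanone O–C3 bond (last skeletal bond); then C1–C2 (opens the ten-membered carbocycle); then C6–C7 with the lactone C–O. This leaves enynal 7 (C2–C6, C15) and allyl bromide 20 (C1, C7–C14).
- Forward order of rings: cis-fused α-methylene-γ-lactone (indium Barbier, step 12), then the ten-membered carbocycle (CrCl2/NiCl2 alkynylation, step 15), then the furanone bridge by transannular cyclisation (step 17), then tiglate and desilylation.
- Stereochemistry: C10 from a copper–bis(oxazoline) pyruvate aldol; C8 from a CBS reduction; C7 and C6 from the Barbier step (relayed from C8; Z-allylindium gives syn, hence the cis-lactone); the C4=C5 geometry from anti-hydroalumination/iodination of butynediol.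
- Enabling feature: the tertiary C10–OH is α′ to the C1 ketone and the C2≡C3 bond lies inside the C1–C10 carbocycle, so O10 and C3 are 1,4 across C1. A 5-endo-dig attack closes the furanone (O, C3, C2, C1, C10) and so turns a monocyclic cyclodec-4-en-2-ynone into the 11-oxabicyclo[6.2.1]undecane core.
- Helpers: a methyl furanoside ring ties C1 (aldehyde level) to O8 from step 8 to step 14; O15 carries a tert-butyldiphenylsilyl group to the last step.

Key step: step 17

Remark: the target is taken exactly as drawn, with the cis-fused 6,12-lactone. Germacrane numbering is used throughout: C1 ketone, C2/C3 furanone CH and O-bearing carbon, C4=C5, C6 lactone O–CH, C7, C8 ester-bearing CH, C9 CH2, C10 quaternary carbon with methyl C14, C11–C13 methylene lactone, C15 hydroxymethyl.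

**Route**

Step 1
Reactants: 1 but-2-yne-1,4-diol
Product: 2 4-(tert-butyldiphenylsilyloxy)but-2-yn-1-ol
Conditions: NaH (1.0 equiv), THF, 0 °C; tBuPh2SiCl (1.0 equiv), 0 °C to rt
Reagents that add atoms: tert-butyl(chloro)diphenylsilane, CC(C)(C)[Si](Cl)(c1ccccc1)c1ccccc1
Why: Monosilylation of a symmetrical diol through its monosodium alkoxide (O-silylation) should give the mono-ether, and the bulky silyl group is chosen to survive every later acidic step.

Step 2
Reactants: 2 4-(tert-butyldiphenylsilyloxy)but-2-yn-1-ol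
Product: 4 (Z)-4-(tert-butyldiphenylsilyloxy)-3-iodobut-2-en-1-ol, via cyclic sodium alkenylalanate 3 (not isolated)
Conditions: NaAlH2(OCH2CH2OMe)2, THF, 0 °C; then I2, −78 °C to 0 °C
Reagents that add atoms: iodine, II
Why: Hydroxyl-directed anti-hydroalumination of the propargylic alcohol places aluminium on the distal alkyne carbon in a five-membered chelate, and iodinolysis with retention should give the vinyl iodide with iodine cis to the hydroxymethyl group, the geometry that becomes the ring C4=C5 bond.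

Step 3
Reactants: 4 (Z)-4-(tert-butyldiphenylsilyloxy)-3-iodobut-2-en-1-ol; 5 ethynyltrimethylsilane
Product: 6 (E)-3-[(tert-butyldiphenylsilyloxy)methyl]-5-(trimethylsilyl)pent-2-en-4-yn-1-ol (alkyne cis to CH2OH)
Conditions: PdCl2(PPh3)2 (3 mol %), CuI (6 mol %), Et3N, THF, rt
Reagents that add atoms: none
Why: Sonogashira coupling proceeds with retention at the vinyl iodide, so the alkyne (C2, C3) should end up cis to the carbon that becomes C6.

Step 4
Reactants: 6 (E)-3-[(tert-butyldiphenylsilyloxy)methyl]-5-(trimethylsilyl)pent-2-en-4-yn-1-ol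
Product: 7 (E)-3-[(tert-butyldiphenylsilyloxy)methyl]-5-(trimethylsilyl)pent-2-en-4-ynal (alkyne cis to CHO)
Conditions: MnO2 (activated, excess), CH2Cl2, rt
Reagents that add atoms: none
Why: MnO2 oxidises allylic alcohols to enals under neutral conditions that should leave both silyl groups and the alkene geometry untouched.

Step 5
Reactants: 8 4-methylpent-3-en-2-one (mesityl oxide)
Product: 9 4-methyl-2-(trimethylsilyloxy)penta-1,3-diene
Conditions: LiN(iPr)2, Me3SiCl (internal quench), THF, −78 °C
Reagents that add atoms: chlorotrimethylsilane, C[Si](C)(C)Cl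
Why: Kinetic α′-deprotonation of the enone with in situ silyl trapping (silyl enol ether formation) should give the cross-conjugated 2-silyloxydiene.

Step 6
Reactants: 9 4-methyl-2-(trimethylsilyloxy)penta-1,3-diene; 10 methyl pyruvate
Product: 11 methyl (R)-2,6-dimethyl-4-oxo-2-(trimethylsilyloxy)hept-5-enoate
Conditions: Cu(OTf)2 (10 mol %), (R,R)-tBu-box (11 mol %), THF, −78 °C
Reagents that add atoms: none
Why: A copper–bis(oxazoline)-catalysed Mukaiyama aldol addition to the bidentate-bound pyruvate, with the ligand enantiomer chosen to leave the Re face of the ketone open, should set the C10 carbinol (R) and deliver it as its silyl ether by silyl transfer, the gem-dimethyl terminus of the diene disfavouring a hetero-Diels–Alder path.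

Step 7
Reactants: 11 methyl (R)-2,6-dimethyl-4-oxo-2-(trimethylsilyloxy)hept-5-enoate
Product: 13 (3R,5R)-3-hydroxy-3-methyl-5-(2-methylprop-1-enyl)oxolan-2-one, via hydroxy ester 12 (not isolated)
Conditions: (S)-Me-CBS oxazaborolidine (20 mol %), catecholborane, toluene, −78 °C; aqueous work-up; then Bu4NF, THF, 0 °C to rt
Reagents that add atoms: none
Why: Corey–Bakshi–Shibata reduction, in which the alkenyl group acts as the large substituent, should set C8 (R) under catalyst control, and fluoride desilylation then lets the C8 oxygen close the γ-lactone onto the methyl ester (hydroxyl cis to the alkenyl group).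

Step 8
Reactants: 13 (3R,5R)-3-hydroxy-3-methyl-5-(2-methylprop-1-enyl)oxolan-2-one
Product: 15 (3R,5R)-2-methoxy-3-methyl-5-(2-methylprop-1-enyl)oxolan-3-ol (anomers), via lactol 14 (not isolated)
Conditions: iBu2AlH (2.2 equiv), CH2Cl2, −78 °C; then MeOH, PPTS (cat.), rt
Reagents that add atoms: methanol, CO
Why: Low-temperature iBu2AlH reduction stops at the lactol, and acid-catalysed acetalisation with methanol (Fischer-type glycosidation) locks C1 at the aldehyde level in a furanoside ring that also masks O8, the anomeric mixture being inconsequential.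

Step 9
Reactants: 15 (3R,5R)-2-methoxy-3-methyl-5-(2-methylprop-1-enyl)oxolan-3-ol
Product: 17 (2R,4R)-4-hydroxy-5-methoxy-4-methyloxolane-2-carbaldehyde, via ozonide 16 (not isolated)
Conditions: O3, CH2Cl2, −78 °C; then Me2S, −78 °C to rt
Reagents that add atoms: ozone, [O-][O+]=O
Why: Ozonolysis of the electron-rich trisubstituted alkene with reductive work-up should give the α-alkoxy aldehyde at C7 without touching the acetal or the C8 stereocentre.

Step 10
Reactants: 17 (2R,4R)-4-hydroxy-5-methoxy-4-methyloxolane-2-carbaldehyde; 18 methyl acrylate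
Product: 19 methyl 2-{hydroxy[(2R,4R)-4-hydroxy-5-methoxy-4-methyloxolan-2-yl]methyl}prop-2-enoate (carbinol epimers)
Conditions: 18 (excess), DABCO (0.5 equiv), MeOH, rt, prolonged
Reagents that add atoms: none
Why: The Morita–Baylis–Hillman reaction of an activated α-alkoxy aldehyde attaches C11–C13 to C7, and the configuration of the new carbinol is irrelevant because it is erased in step 11.

Step 11
Reactants: 19 methyl 2-{hydroxy[(2R,4R)-4-hydroxy-5-methoxy-4-methyloxolan-2-yl]methyl}prop-2-enoate
Product: 20 methyl (Z)-2-(bromomethyl)-3-[(2R,4R)-4-hydroxy-5-methoxy-4-methyloxolan-2-yl]prop-2-enoate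
Conditions: NBS, Me2S, CH2Cl2, 0 °C to rt
Reagents that add atoms: N-bromosuccinimide, O=C1CCC(=O)N1Br
Why: The bromodimethylsulfonium reagent (Corey–Kim type) activates the allylic hydroxyl and bromide attacks in SN2′ fashion to give the (Z)-2-(bromomethyl)enoate, the hindered tertiary hydroxyl being expected to stay free.

Step 12
Reactants: 20 methyl (Z)-2-(bromomethyl)-3-[(2R,4R)-4-hydroxy-5-methoxy-4-methyloxolan-2-yl]prop-2-enoate; 7 (E)-3-[(tert-butyldiphenylsilyloxy)methyl]-5-(trimethylsilyl)pent-2-en-4-ynal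
Product: 22 (4R,5S)-5-[(E)-2-[(tert-butyldiphenylsilyloxy)methyl]-4-(trimethylsilyl)but-1-en-3-ynyl]-4-[(2R,4R)-4-hydroxy-5-methoxy-4-methyloxolan-2-yl]-3-methylideneoxolan-2-one (cis-lactone), via syn-hydroxy ester 21 (not isolated)
Conditions: indium powder, THF/H2O (1:1), rt; then CSA (cat.), CH2Cl2, rt
Reagents that add atoms: none
Why: The indium Barbier allylation should pass through a closed chair in which the Z γ-substituent is axial (syn adduct, hence the cis-lactone after acid-catalysed lactonisation), and with H8 held in the allyl plane by allylic 1,3-strain the aldehyde is expected to approach past the indium-binding ring oxygen O8 and anti to ring carbon C9, which sets C7 (R) and C6 (S).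

Step 13
Reactants: 22 cis-lactone with trimethylsilyl alkyne
Product: 23 (4R,5S)-5-[(E)-2-[(tert-butyldiphenylsilyloxy)methyl]-4-iodobut-1-en-3-ynyl]-4-[(2R,4R)-4-hydroxy-5-methoxy-4-methyloxolan-2-yl]-3-methylideneoxolan-2-one
Conditions: NIS, AgNO3 (10 mol %), acetone, rt, dark
Reagents that add atoms: N-iodosuccinimide, O=C1CCC(=O)N1I
Why: Silver-catalysed iododesilylation of the alkynylsilane should give the 1-iodoalkyne directly under neutral conditions tolerated by the methylene lactone and the acetal.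

Step 14
Reactants: 23 iodoalkyne methyl furanoside
Product: 24 (4R,5S)-4-[(2R,4R)-4,5-dihydroxy-4-methyloxolan-2-yl]-5-[(E)-2-[(tert-butyldiphenylsilyloxy)methyl]-4-iodobut-1-en-3-ynyl]-3-methylideneoxolan-2-one (lactol, anomers)
Conditions: AcOH/THF/H2O (3:1:1), 45 °C
Reagents that add atoms: water, O
Why: Mild aqueous acid hydrolysis of the furanoside (glycoside hydrolysis) should unmask C1 as the lactol while the tert-butyldiphenylsilyl ether, the iodoalkyne and the lactone persist.

Step 15
Reactants: 24 iodoalkyne lactol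
Product: 25 (6S,7R,8R,10R)-15-(tert-butyldiphenylsilyloxy)-1,8,10-trihydroxygermacra-4,11(13)-dien-2-yn-6,12-olide (ten-membered carbocycle, C3 cis to C6 on C4=C5, C1 epimers)
Conditions: CrCl2 (10 equiv), NiCl2 (5 mol %), THF, 2 mM, rt
Reagents that add atoms: none
Why: Intramolecular Nozaki–Hiyama–Kishi alkynylation at high dilution, in which the alkynylchromium formed via nickel adds to the open-chain aldehyde form of the lactol, should close the carbocycle at C1–C2 without a lasting new stereocentre (C1 is oxidised next) and frees the 8-hydroxyl.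

Step 16
Reactants: 25 ten-membered triol
Product: 26 (6S,7R,8R,10R)-15-(tert-butyldiphenylsilyloxy)-8,10-dihydroxy-1-oxogermacra-4,11(13)-dien-2-yn-6,12-olide (α′-hydroxy ynone)
Conditions: MnO2 (activated, excess), CH2Cl2, rt
Reagents that add atoms: none
Why: MnO2 oxidises the propargylic C1 carbinol selectively over the saturated secondary 8-hydroxyl and the tertiary 10-hydroxyl, giving the conjugated ynone.

Step 17
Reactants: 26 α′-hydroxy ynone
Product: 27 (6S,7R,8R,10R)-15-(tert-butyldiphenylsilyloxy)-8-hydroxy-1-oxo-3,10-epoxygermacra-2,4,11(13)-trien-6,12-olide (bridged 3(2H)-furanone)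
Conditions: (p-CF3C6H4)3PAuCl (5 mol %), AgOTf (5 mol %), toluene, rt
Reagents that add atoms: none
Why: The cationic gold phosphine complex π-activates the C2≡C3 bond of the ynone, the tertiary C10 hydroxyl (α′ to the C1 carbonyl, hence 1,4 to C3) adds anti to gold at C3, and protodeauration at C2 gives the 3(2H)-furanone. The closest known reaction type is the gold-catalysed cycloisomerisation of α′-hydroxy ynones to 3(2H)-furanones, here run transannularly. The one ring that closes is the five-membered furanone (O, C3, C2, C1, C10) in a 5-endo-dig mode, which at the same stroke converts the cyclodecenynone into the 11-oxabicyclo[6.2.1]undecane core. No new stereocentre is formed: C10 keeps its configuration because only its O–H bond reacts, and the lactone fusion and alkene geometry are already fixed. The step needs O10 rather than the free 8-hydroxyl to attack, and C3 rather than C2 to be attacked; O8 could reach C3 only through a seven-membered bridge and O10 could reach C2 only by a 4-exo closure, while ynone polarisation makes C3 the electrophilic carbon. Release of the bending strain of the alkyne in the ten-membered ring and formation of the vinylogous ester should drive the isomerisation.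

Step 18
Reactants: 27 bridged furanone alcohol; 28 (E)-2-methylbut-2-enoyl chloride (tigloyl chloride)
Product: 29 15-O-tert-butyldiphenylsilyl ether of the target (8-tiglate)
Conditions: 28 (2 equiv), pyridine, DMAP (cat.), CH2Cl2, 0 °C to rt
Reagents that add atoms: none
Why: DMAP-catalysed acylation of the only free hydroxyl installs the C8 ester with retention at C8 and of the E geometry of the acyl group.

Step 19
Reactants: 29 silyl-protected target
Product: 30 (6S,7R,8R,10R)-15-hydroxy-1-oxo-3,10-epoxygermacra-2,4,11(13)-trien-6,12-olid-8-yl (E)-2-methylbut-2-enoate (C4=C5 Z, cis-fused lactone; target)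
Conditions: HF·pyridine, THF/pyridine, 0 °C to rt
Reagents that add atoms: none
Why: Buffered fluoride desilylation should cleave the primary allylic silyl ether without conjugate addition to the methylene lactone or loss of the tiglate.

**Compound list**
1 | but-2-yne-1,4-diol | OCC#CCO | starting material
2 | 4-(tert-butyldiphenylsilyloxy)but-2-yn-1-ol | OCC#CCO[Si](c1ccccc1)(c1ccccc1)C(C)(C)C | intermediate
3 | cyclic sodium alkenylalanate (five-membered C–Al–O chelate, Al on the carbon bearing CH2OSi) | [Na+].COCCO[Al-]1(OCCOC)OCC=C1CO[Si](c1ccccc1)(c1ccccc1)C(C)(C)C | intermediate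
4 | (Z)-4-(tert-butyldiphenylsilyloxy)-3-iodobut-2-en-1-ol | OC/C=C(\I)CO[Si](c1ccccc1)(c1ccccc1)C(C)(C)C | intermediate
5 | ethynyltrimethylsilane | C#C[Si](C)(C)C | starting material
6 | (E)-3-[(tert-butyldiphenylsilyloxy)methyl]-5-(trimethylsilyl)pent-2-en-4-yn-1-ol | OC/C=C(\C#C[Si](C)(C)C)CO[Si](c1ccccc1)(c1ccccc1)C(C)(C)C | intermediate
7 | (E)-3-[(tert-butyldiphenylsilyloxy)methyl]-5-(trimethylsilyl)pent-2-en-4-ynal | O=C/C=C(\C#C[Si](C)(C)C)CO[Si](c1ccccc1)(c1ccccc1)C(C)(C)C | intermediate
8 | 4-methylpent-3-en-2-one (mesityl oxide) | CC(=O)C=C(C)C | starting material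
9 | 4-methyl-2-(trimethylsilyloxy)penta-1,3-diene | C=C(O[Si](C)(C)C)C=C(C)C | intermediate
10 | methyl pyruvate | CC(=O)C(=O)OC | starting material
11 | methyl (R)-2,6-dimethyl-4-oxo-2-(trimethylsilyloxy)hept-5-enoate | COC(=O)[C@@](C)(CC(=O)C=C(C)C)O[Si](C)(C)C | intermediate
12 | methyl (2R,4R)-4-hydroxy-2,6-dimethyl-2-(trimethylsilyloxy)hept-5-enoate | COC(=O)[C@@](C)(C[C@@H](O)C=C(C)C)O[Si](C)(C)C | intermediate
13 | (3R,5R)-3-hydroxy-3-methyl-5-(2-methylprop-1-enyl)oxolan-2-one | O=C1[C@](C)(O)C[C@H](C=C(C)C)O1 | intermediate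
14 | (3R,5R)-3-methyl-5-(2-methylprop-1-enyl)oxolane-2,3-diol (lactol, anomers) | OC1[C@](C)(O)C[C@H](C=C(C)C)O1 | intermediate
15 | (3R,5R)-2-methoxy-3-methyl-5-(2-methylprop-1-enyl)oxolan-3-ol (anomers) | COC1[C@](C)(O)C[C@H](C=C(C)C)O1 | intermediate
16 | ozonide of 15 (5,5-dimethyl-1,2,4-trioxolan-3-yl in place of the alkenyl group) | COC1[C@](C)(O)C[C@H](C2OOC(C)(C)O2)O1 | intermediate
17 | (2R,4R)-4-hydroxy-5-methoxy-4-methyloxolane-2-carbaldehyde | COC1[C@](C)(O)C[C@H](C=O)O1 | intermediate
18 | methyl acrylate | C=CC(=O)OC | starting material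
19 | methyl 2-{hydroxy[(2R,4R)-4-hydroxy-5-methoxy-4-methyloxolan-2-yl]methyl}prop-2-enoate | COC1[C@](C)(O)C[C@H](C(O)C(=C)C(=O)OC)O1 | intermediate
20 | methyl (Z)-2-(bromomethyl)-3-[(2R,4R)-4-hydroxy-5-methoxy-4-methyloxolan-2-yl]prop-2-enoate | COC1[C@](C)(O)C[C@H](/C=C(\CBr)C(=O)OC)O1 | intermediate
21 | methyl (5E)-6-[(tert-butyldiphenylsilyloxy)methyl]-4-hydroxy-3-[(2R,4R)-4-hydroxy-5-methoxy-4-methyloxolan-2-yl]-2-methylidene-8-(trimethylsilyl)oct-5-en-7-ynoate (syn adduct, C6 and C7 as in 22) | C=C(C(=O)OC)[C@@H]([C@@H](O)/C=C(/CO[Si](c1ccccc1)(c1ccccc1)C(C)(C)C)C#C[Si](C)(C)C)[C@H]1C[C@@](C)(O)C(OC)O1 | intermediate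
22 | (4R,5S)-5-[(E)-2-[(tert-butyldiphenylsilyloxy)methyl]-4-(trimethylsilyl)but-1-en-3-ynyl]-4-[(2R,4R)-4-hydroxy-5-methoxy-4-methyloxolan-2-yl]-3-methylideneoxolan-2-one | C=C1C(=O)O[C@@H](/C=C(/CO[Si](c2ccccc2)(c2ccccc2)C(C)(C)C)C#C[Si](C)(C)C)[C@H]1[C@H]3C[C@@](C)(O)C(OC)O3 | intermediate
23 | (4R,5S)-5-[(E)-2-[(tert-butyldiphenylsilyloxy)methyl]-4-iodobut-1-en-3-ynyl]-4-[(2R,4R)-4-hydroxy-5-methoxy-4-methyloxolan-2-yl]-3-methylideneoxolan-2-one | C=C1C(=O)O[C@@H](/C=C(/CO[Si](c2ccccc2)(c2ccccc2)C(C)(C)C)C#CI)[C@H]1[C@H]3C[C@@](C)(O)C(OC)O3 | intermediate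
24 | (4R,5S)-4-[(2R,4R)-4,5-dihydroxy-4-methyloxolan-2-yl]-5-[(E)-2-[(tert-butyldiphenylsilyloxy)methyl]-4-iodobut-1-en-3-ynyl]-3-methylideneoxolan-2-one | C=C1C(=O)O[C@@H](/C=C(/CO[Si](c2ccccc2)(c2ccccc2)C(C)(C)C)C#CI)[C@H]1[C@H]3C[C@@](C)(O)C(O)O3 | intermediate
25 | (6S,7R,8R,10R)-15-(tert-butyldiphenylsilyloxy)-1,8,10-trihydroxygermacra-4,11(13)-dien-2-yn-6,12-olide (C1 epimers) | C=C1C(=O)O[C@H]2/C=C(/CO[Si](c3ccccc3)(c3ccccc3)C(C)(C)C)C#CC(O)[C@](C)(O)C[C@@H](O)[C@@H]12 | intermediate
26 | (6S,7R,8R,10R)-15-(tert-butyldiphenylsilyloxy)-8,10-dihydroxy-1-oxogermacra-4,11(13)-dien-2-yn-6,12-olide | C=C1C(=O)O[C@H]2/C=C(/CO[Si](c3ccccc3)(c3ccccc3)C(C)(C)C)C#CC(=O)[C@](C)(O)C[C@@H](O)[C@@H]12 | intermediate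
27 | (6S,7R,8R,10R)-15-(tert-butyldiphenylsilyloxy)-8-hydroxy-1-oxo-3,10-epoxygermacra-2,4,11(13)-trien-6,12-olide | C=C1C(=O)O[C@H]2/C=C(/CO[Si](c4ccccc4)(c4ccccc4)C(C)(C)C)C3=CC(=O)[C@@](C)(C[C@@H](O)[C@@H]12)O3 | intermediate
28 | (E)-2-methylbut-2-enoyl chloride (tigloyl chloride) | C/C=C(\C)C(Cl)=O | starting material
29 | 15-O-tert-butyldiphenylsilyl ether of 30 | C=C1C(=O)O[C@H]2/C=C(/CO[Si](c4ccccc4)(c4ccccc4)C(C)(C)C)C3=CC(=O)[C@@](C)(C[C@@H](OC(=O)/C(C)=C/C)[C@@H]12)O3 | intermediate
30 | (6S,7R,8R,10R)-15-hydroxy-1-oxo-3,10-epoxygermacra-2,4,11(13)-trien-6,12-olid-8-yl (E)-2-methylbut-2-enoate | C=C1C(=O)O[C@H]2/C=C(/CO)C3=CC(=O)[C@@](C)(C[C@@H](OC(=O)/C(C)=C/C)[C@@H]12)O3 | target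

**Count and risks**
Total step count: 19. Longest linear sequence: 15 steps (steps 5 to 19, from 8); the enynal branch (steps 1 to 4) joins at step 12.

Step 15 (ring closure on the lactol). What may go wrong: the γ-lactol opens too slowly to the aldehyde, so that protonolysis of the alkynylchromium or intermolecular coupling outruns the ten-membered ring closure. Fallback, from 24 back to 29: the aldehyde is freed for good before the ring is closed. Reduction of 24 (NaBH4, CeCl3, MeOH, −40 °C) gives the open-chain triol F1. Its 1,2-diol is masked (2,2-dimethoxypropane, PPTS) as the acetonide F2. The now unique secondary 8-hydroxyl is esterified with 28 (pyridine, DMAP) to the tiglate acetonide F3. Aqueous AcOH releases the diol tiglate F4. TEMPO/PhI(OAc)2 oxidises the primary alcohol to the α-hydroxy aldehyde F5, which has no hydroxyl left to form a lactol. The same CrCl2/NiCl2 closure should then give the ten-membered diol tiglate F6, MnO2 the ynone tiglate F7, and the gold cyclisation of step 17 leads directly to 29.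

Step 12 (indium allylation). What may go wrong: poor facial selectivity on the allylindium (approach past C9 instead of O8) or erosion of the syn relationship, giving C6/C7 diastereomers. Fallback, from 19 (with 7) back to 22: the bond is made by a catalyst-controlled allylboration. Acetylation of 19 (Ac2O, pyridine) gives the allylic acetate F8. Copper-catalysed SN2′ borylation (B2pin2, CuCl, KOtBu) gives the (Z)-allylboronate F9. Its addition to 7 under a chiral BINOL-derived phosphoric acid ((R)-TRIP, toluene, −30 °C) runs through a closed six-membered transition state in which the catalyst fixes the aldehyde face and the Z-boronate enforces syn; lactonisation with CSA returns 22 via 21.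

Step 17 (transannular cyclisation). What may go wrong: the free 8-hydroxyl interferes (reversible hemiketal formation at C1, or conjugate addition), or the strained ynone is hydrated instead of closing 5-endo. Fallback, from 26 back to 27: the classical amine route. Diethylamine (EtOH, rt) adds to the ynone to give the β-(diethylamino)enone F10. Aqueous AcOH then hydrolyses the enaminone to the 1,3-diketone, whose C3 carbonyl is captured by O10 and dehydrated to the furanone 27.

**Further compounds**
F1 | step 15 | open-chain triol from 24 (C1 CH2OH, 8-OH, 10-OH, iodoalkyne) | C=C1C(=O)O[C@@H](/C=C(/CO[Si](c2ccccc2)(c2ccccc2)C(C)(C)C)C#CI)[C@H]1[C@H](O)C[C@@](C)(O)CO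
F2 | step 15 | 1,10-O-isopropylidene acetal of F1 | C=C1C(=O)O[C@@H](/C=C(/CO[Si](c2ccccc2)(c2ccccc2)C(C)(C)C)C#CI)[C@H]1[C@H](O)C[C@]3(C)COC(C)(C)O3
F3 | step 15 | 8-O-tiglate of F2 | C=C1C(=O)O[C@@H](/C=C(/CO[Si](c2ccccc2)(c2ccccc2)C(C)(C)C)C#CI)[C@H]1[C@H](OC(=O)/C(C)=C/C)C[C@]3(C)COC(C)(C)O3
F4 | step 15 | 1,10-diol 8-tiglate | C=C1C(=O)O[C@@H](/C=C(/CO[Si](c2ccccc2)(c2ccccc2)C(C)(C)C)C#CI)[C@H]1[C@H](OC(=O)/C(C)=C/C)C[C@@](C)(O)CO
F5 | step 15 | C1 α-hydroxy aldehyde 8-tiglate | C=C1C(=O)O[C@@H](/C=C(/CO[Si](c2ccccc2)(c2ccccc2)C(C)(C)C)C#CI)[C@H]1[C@H](OC(=O)/C(C)=C/C)C[C@@](C)(O)C=O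
F6 | step 15 | ten-membered 1,10-diol 8-tiglate (C1 epimers) | C=C1C(=O)O[C@H]2/C=C(/CO[Si](c3ccccc3)(c3ccccc3)C(C)(C)C)C#CC(O)[C@](C)(O)C[C@@H](OC(=O)/C(C)=C/C)[C@@H]12
F7 | step 15 | ten-membered α′-hydroxy ynone 8-tiglate | C=C1C(=O)O[C@H]2/C=C(/CO[Si](c3ccccc3)(c3ccccc3)C(C)(C)C)C#CC(=O)[C@](C)(O)C[C@@H](OC(=O)/C(C)=C/C)[C@@H]12
F8 | step 12 | allylic acetate of 19 | COC1[C@](C)(O)C[C@H](C(OC(C)=O)C(=C)C(=O)OC)O1
F9 | step 12 | methyl (E)-3-[(2R,4R)-4-hydroxy-5-methoxy-4-methyloxolan-2-yl]-2-[(4,4,5,5-tetramethyl-1,3,2-dioxaborolan-2-yl)methyl]prop-2-enoate | COC1[C@](C)(O)C[C@H](/C=C(\CB2OC(C)(C)C(C)(C)O2)C(=O)OC)O1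
F10 | step 17 | β-(diethylamino)enone from 26 (NEt2 on C3) | C=C1C(=O)O[C@H]2/C=C(/CO[Si](c3ccccc3)(c3ccccc3)C(C)(C)C)C(N(CC)CC)=CC(=O)[C@](C)(O)C[C@@H](O)[C@@H]12
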